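## Retrosynthetic overview

1. The 18-membered macrolide (C1–C17, lactone O, through the oxazole) is closed last at the C7–C8 oxazole–alkene bond by intramolecular Stille coupling, after esterifying C17–OH with the C1–C7 stannyl dienoic acid 43 (Evans aldol sets C4/C5).
2. The oxazole ring (O, C8, C9, C10, N) is built on the C10 carboxyl group via amide, acyl isocyanate and oxazol-4(5H)-one; the C22–C23 bond comes from opening methyl (S)-2-methylglycidate with the C21≡C22 acetylide (C24), followed by Lindlar reduction.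
3. Structural feature used: the oxolane O/C16/C17/C18/C19 carries Br at C18 anti to the ring O–C19 bond, a quaternary C19 and a methyl ether on the exocyclic C15. This is the pattern left when the oxygen of a C15–C16 epoxide opens a C18/C19 bromonium ion and methanol opens the resulting epoxonium ion, so C18–Br, O–C19 and C15–OMe are disconnected together to the cis-epoxy (E)-alkene 16.
4. 16 comes from (S)-citronellal (C10–C15, C13 stereocentre) by Z-olefination, Sharpless epoxidation, ozonolytic esterification and Felkin addition of the C18–C22 alkenylzincate made from trimethylsilylacetylene and propargyl bromide.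
5. Order of ring formation: oxolane (step 10), oxazole (steps 16–17), macrocycle (step 28).

Key step: step 10

Remark: atom numbers C1–C25 follow the macrolide chain (C1 lactone carbonyl; C8/C9/C10 = oxazole C4/C5/C2; C17 lactone carbinol; C25 carboxyl carbon). CIP descriptors in the names belong to each compound; some change letter without any change of geometry when substituent priorities change (for example C16 and C17).

## Route

Step 1
Reactants: 1 (S)-citronellal
Product: 2 methyl (2Z,5S)-5,9-dimethyldeca-2,8-dienoate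
Conditions: (CF3CH2O)2P(O)CH2CO2Me, KHMDS, 18-crown-6, THF, −78 °C
Reagents that add atoms: methyl bis(2,2,2-trifluoroethyl)phosphonoacetate, COC(=O)CP(=O)(OCC(F)(F)F)OCC(F)(F)F
Why: Still–Gennari olefination of an unhindered aliphatic aldehyde under dissociating conditions should give the kinetic (Z)-enoate (C15=C16), and the β-stereocentre C13 cannot epimerise.

Step 2
Reactants: 2 methyl (2Z,5S)-5,9-dimethyldeca-2,8-dienoate
Product: 3 (2Z,5S)-5,9-dimethyldeca-2,8-dien-1-ol
Conditions: DIBAL-H, CH2Cl2, −78 °C; Rochelle salt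
Reagents that add atoms: none
Why: DIBAL-H 1,2-reduction of the conjugated ester gives the allylic alcohol and leaves both alkenes and the Z geometry untouched.

Step 3
Reactants: 3 (2Z,5S)-5,9-dimethyldeca-2,8-dien-1-ol
Product: 4 [(2S,3R)-3-[(2S)-2,6-dimethylhept-5-en-1-yl]oxiran-2-yl]methanol
Conditions: Ti(OiPr)4 (10 mol%), L-(+)-DIPT (12 mol%), t-BuOOH, 4 Å MS, CH2Cl2, −20 °C
Reagents that add atoms: tert-butyl hydroperoxide, CC(C)(C)OO
Why: Sharpless asymmetric epoxidation touches only the allylic-alcohol alkene, and L-(+)-tartrate delivers oxygen to the face of the Z-alkene that gives the (2S,3R) cis-epoxy alcohol (C15 R, C16 S here), reagent control overriding the remote C13 centre.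

Step 4
Reactants: 4 [(2S,3R)-3-[(2S)-2,6-dimethylhept-5-en-1-yl]oxiran-2-yl]methanol
Product: 5 methyl (4S)-5-[(2R,3S)-3-(hydroxymethyl)oxiran-2-yl]-4-methylpentanoate
Conditions: O3, NaOH/MeOH, CH2Cl2, −78 °C
Reagents that add atoms: ozone, [O-][O+]=O; methanol, CO
Why: Ozonolysis in methanolic NaOH (Marshall conditions) converts the one remaining alkene directly into the C10 methyl ester via the methoxy hydroperoxide/hemiacetal, while the epoxide and the primary alcohol should survive the short exposure at −78 °C.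

Step 5
Reactants: 5 methyl (4S)-5-[(2R,3S)-3-(hydroxymethyl)oxiran-2-yl]-4-methylpentanoate
Product: 6 methyl (4S)-5-[(2R,3R)-3-formyloxiran-2-yl]-4-methylpentanoate
Conditions: Dess–Martin periodinane, NaHCO3, CH2Cl2, 0 °C to rt
Reagents that add atoms: none
Why: Buffered Dess–Martin oxidation gives the cis-epoxy aldehyde without epimerisation at C16 or epoxide opening; the aldehyde is used at once.

Step 6
Reactants: 7 ethynyltrimethylsilane; 8 propargyl bromide
Product: 10 trimethyl(penta-1,4-diyn-1-yl)silane, via silylethynylmagnesium bromide 9 (not isolated)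
Conditions: EtMgBr, THF, 0 °C to rt; CuCl (5 mol%), 8, THF, 50 °C
Reagents that add atoms: none
Why: Copper-catalysed SN2 coupling of an alkynyl Grignard reagent with propargyl bromide is the standard entry to skipped diynes, the silyl group blocking one terminus.

Step 7
Reactants: 10 trimethyl(penta-1,4-diyn-1-yl)silane
Product: 12 [(4E)-5-iodo-4-methylpent-4-en-1-yn-1-yl]trimethylsilane, via alkenyldimethylalane 11 (not isolated)
Conditions: AlMe3, Cp2ZrCl2 (20 mol%), CH2Cl2, 0 °C to rt; I2, THF, −30 to 0 °C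
Reagents that add atoms: trimethylaluminium, C[Al](C)C; iodine, II
Why: Negishi zirconium-catalysed carboalumination adds Me–Al syn and regioselectively to the terminal alkyne only (the silylalkyne is inert), and iodinolysis with retention gives the (E)-iodide that fixes the C18=C19 geometry.

Step 8
Reactants: 12 [(4E)-5-iodo-4-methylpent-4-en-1-yn-1-yl]trimethylsilane; 6 methyl (4S)-5-[(2R,3R)-3-formyloxiran-2-yl]-4-methylpentanoate
Product: 15 methyl (4S)-5-[(2R,3S)-3-[(1S,2E)-1-hydroxy-3-methyl-6-(trimethylsilyl)hex-2-en-5-yn-1-yl]oxiran-2-yl]-4-methylpentanoate, via alkenyllithium 13 (not isolated), via lithium alkenyldimethylzincate 14 (not isolated)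
Conditions: t-BuLi (2 equiv), Et2O, −78 °C; Me2Zn, −78 °C; then 6, −78 °C; aq. NH4Cl
Reagents that add atoms: none
Why: Iodine–lithium exchange with retention and transmetalation to the zincate give a nucleophile that adds to the aldehyde but not to the ester, and 1,2-addition to the cis-epoxy aldehyde should follow the Felkin–Anh/Cornforth model (epoxide C–O anti to the incoming alkenyl group), giving mainly the anti epoxy alcohol with (S)-C17.

Step 9
Reactants: 15 methyl (4S)-5-[(2R,3S)-3-[(1S,2E)-1-hydroxy-3-methyl-6-(trimethylsilyl)hex-2-en-5-yn-1-yl]oxiran-2-yl]-4-methylpentanoate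
Product: 16 methyl (4S)-5-[(2R,3R)-3-[(1S,2E)-1-[(tert-butyldimethylsilyl)oxy]-3-methyl-6-(trimethylsilyl)hex-2-en-5-yn-1-yl]oxiran-2-yl]-4-methylpentanoate
Conditions: TBSCl, imidazole, DMAP (cat.), DMF, rt
Reagents that add atoms: tert-butyldimethylsilyl chloride, CC(C)(C)[Si](C)(C)Cl
Why: Silylation with TBSCl/imidazole is neutral enough to leave the epoxide intact and installs the C17 ether that later steers the bromonium face.

Step 10
Reactants: 16 methyl (4S)-5-[(2R,3R)-3-[(1S,2E)-1-[(tert-butyldimethylsilyl)oxy]-3-methyl-6-(trimethylsilyl)hex-2-en-5-yn-1-yl]oxiran-2-yl]-4-methylpentanoate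
Product: 19 methyl (4S,6S)-6-[(2R,3R,4S,5R)-4-bromo-3-[(tert-butyldimethylsilyl)oxy]-5-methyl-5-[3-(trimethylsilyl)prop-2-yn-1-yl]oxolan-2-yl]-6-methoxy-4-methylhexanoate, via bromonium ion 17 (not isolated), via epoxonium ion 18 (not isolated)
Conditions: NBS (1.1 equiv), MeOH (3–5 equiv), (CF3)2CHOH, 4 Å MS, 0 °C
Reagents that add atoms: N-bromosuccinimide, BrN1C(=O)CCC1=O; methanol, CO
Why: NBS in HFIP forms the bromonium ion 17 reversibly on the (E)-C18=C19 alkene, the epoxide oxygen opens it anti at the tertiary C19 to give the bicyclic epoxonium ion 18, and methanol opens 18 at the exocyclic C15 with inversion, so that C18–Br, O–C19 and C15–OMe form in one operation. The closest known reaction type is the bromonium-initiated epoxide-opening cascade in HFIP with capture by an external alcohol, combined with 5-endo bromoetherification by a homoallylic oxygen nucleophile. The one ring closed is the oxolane (O, C16, C17, C18, C19), formed in the 5-endo mode with respect to the alkene and Markovnikov at C19. C18 and C19 are set by anti addition across the E alkene (Br and the C19 methyl end cis) with the face chosen by C17: in the envelope transition state the silyloxy group sits outside and Br+ comes to the face bearing H17, so Br ends trans to OTBS; C15 is set by SN2 inversion of the cis-epoxide carbon and C16 keeps its C–O bond. The step needs cyclisation to outrun direct methanolysis of 17, which HFIP (long-lived bromonium ion, hydrogen-bonded and so weakly nucleophilic methanol) and the small amount of methanol should secure, and it needs opening of 18 at C15 rather than C16 or C19, which release of epoxide strain (C15/C16 over C19) and the inductive deactivation and hindrance of C16 next to the C17–O bond should secure. The silylalkyne and the ester are far less reactive towards Br+ than the trisubstituted alkene.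

Step 11
Reactants: 19 methyl (4S,6S)-6-[(2R,3R,4S,5R)-4-bromo-3-[(tert-butyldimethylsilyl)oxy]-5-methyl-5-[3-(trimethylsilyl)prop-2-yn-1-yl]oxolan-2-yl]-6-methoxy-4-methylhexanoate
Product: 20 (4S,6S)-6-[(2R,3R,4S,5R)-4-bromo-3-[(tert-butyldimethylsilyl)oxy]-5-methyl-5-(prop-2-yn-1-yl)oxolan-2-yl]-6-methoxy-4-methylhexanoic acid
Conditions: LiOH, THF/MeOH/H2O, rt; 1 M HCl to pH 3
Reagents that add atoms: lithium hydroxide, [Li+].[OH-]
Why: Saponification of the unhindered methyl ester in aqueous methanol also cleaves the C(sp)–SiMe3 bond, while the ring bromide, flanked by a quaternary carbon and lacking an antiperiplanar β-hydrogen, should survive.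

Step 12
Reactants: 20 (4S,6S)-6-[(2R,3R,4S,5R)-4-bromo-3-[(tert-butyldimethylsilyl)oxy]-5-methyl-5-(prop-2-yn-1-yl)oxolan-2-yl]-6-methoxy-4-methylhexanoic acid; 21 methyl (2S)-2-methyloxirane-2-carboxylate
Product: 23 (4S,6S)-6-[(2R,3R,4S,5R)-4-bromo-3-[(tert-butyldimethylsilyl)oxy]-5-[(5S)-5-hydroxy-6-methoxy-5-methyl-6-oxohex-2-yn-1-yl]-5-methyloxolan-2-yl]-6-methoxy-4-methylhexanoic acid, via dilithio carboxylate acetylide 22 (not isolated)
Conditions: n-BuLi (2.1 equiv), THF, −78 °C; BF3·OEt2; 21, −78 °C; aq. NH4Cl, pH 3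
Reagents that add atoms: none
Why: Yamaguchi–Hirao alkynylation: the lithium carboxylate is inert to n-BuLi at −78 °C, the acetylide activated by BF3 opens the glycidate at its CH2 terminus, and the (S)-quaternary centre of 21 becomes C24 without any bond to it being broken.

Step 13
Reactants: 23 (4S,6S)-6-[(2R,3R,4S,5R)-4-bromo-3-[(tert-butyldimethylsilyl)oxy]-5-[(5S)-5-hydroxy-6-methoxy-5-methyl-6-oxohex-2-yn-1-yl]-5-methyloxolan-2-yl]-6-methoxy-4-methylhexanoic acid
Product: 24 (4S,6S)-6-[(2R,3R,4S,5R)-4-bromo-3-[(tert-butyldimethylsilyl)oxy]-5-[(2Z,5S)-5-hydroxy-6-methoxy-5-methyl-6-oxohex-2-en-1-yl]-5-methyloxolan-2-yl]-6-methoxy-4-methylhexanoic acid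
Conditions: H2 (1 atm), Lindlar catalyst, quinoline, EtOAc, rt
Reagents that add atoms: none
Why: Lindlar semi-hydrogenation adds H2 syn to give the (Z)-C21=C22 alkene and should not touch the unactivated C–Br bond.

Step 14
Reactants: 24 (4S,6S)-6-[(2R,3R,4S,5R)-4-bromo-3-[(tert-butyldimethylsilyl)oxy]-5-[(2Z,5S)-5-hydroxy-6-methoxy-5-methyl-6-oxohex-2-en-1-yl]-5-methyloxolan-2-yl]-6-methoxy-4-methylhexanoic acid
Product: 26 (4S,6S)-6-[(2R,3R,4S,5R)-4-bromo-3-[(tert-butyldimethylsilyl)oxy]-5-[(2Z,5S)-5-[(tert-butyldimethylsilyl)oxy]-6-methoxy-5-methyl-6-oxohex-2-en-1-yl]-5-methyloxolan-2-yl]-6-methoxy-4-methylhexanoic acid, via silyl ester 25 (not isolated)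
Conditions: TBSOTf, 2,6-lutidine, CH2Cl2, 0 °C to rt; AcOH/THF/H2O, rt
Reagents that add atoms: tert-butyldimethylsilyl trifluoromethanesulfonate, CC(C)(C)[Si](C)(C)OS(=O)(=O)C(F)(F)F
Why: TBSOTf silylates the tertiary C24 alcohol, which would otherwise react with oxalyl chloride and Tf2O in steps 16–17, and the labile silyl ester formed at C10 is hydrolysed in the mildly acidic aqueous work-up.

Step 15
Reactants: 26 (4S,6S)-6-[(2R,3R,4S,5R)-4-bromo-3-[(tert-butyldimethylsilyl)oxy]-5-[(2Z,5S)-5-[(tert-butyldimethylsilyl)oxy]-6-methoxy-5-methyl-6-oxohex-2-en-1-yl]-5-methyloxolan-2-yl]-6-methoxy-4-methylhexanoic acid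
Product: 28 primary C10 carboxamide of 26 (all other groups unchanged), via isobutyl carbonic mixed anhydride 27 (not isolated)
Conditions: i-BuOCOCl, N-methylmorpholine, THF, −15 °C; NH3, −15 to 0 °C
Reagents that add atoms: ammonia, N
Why: Mixed-anhydride activation and ammonolysis give the primary amide, the α-quaternary silyloxy C25 ester being too hindered to react with ammonia in the short contact time.

Step 16
Reactants: 28 primary C10 carboxamide of 26
Product: 30 2-substituted 1,3-oxazol-4(5H)-one (ring C2 = C10; C17-OTBS, C24-OTBS, C25 methyl ester), via acyl isocyanate 29 (not isolated)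
Conditions: (COCl)2, ClCH2CH2Cl, 0 to 50 °C; CH2N2, Et2O/CH2Cl2, 0 °C
Reagents that add atoms: oxalyl chloride, O=C(Cl)C(=O)Cl; diazomethane, C=[N+]=[N-]
Why: Primary amides give acyl isocyanates with oxalyl chloride (Speziale reaction), and diazomethane adds to these with loss of N2 to close the oxazol-4(5H)-one, which supplies C8 and C9 of the oxazole.

Step 17
Reactants: 30 2-substituted 1,3-oxazol-4(5H)-one
Product: 31 2-substituted 1,3-oxazol-4-yl trifluoromethanesulfonate (C17-OTBS, C24-OTBS, C25 methyl ester)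
Conditions: Tf2O, Et3N, CH2Cl2, −78 °C
Reagents that add atoms: trifluoromethanesulfonic anhydride, O=S(=O)(OS(=O)(=O)C(F)(F)F)C(F)(F)F
Why: O-triflation of the enol form of the oxazolone aromatises the ring to the oxazol-4-yl triflate, an established electrophile for cross-coupling at C8.

Step 18
Reactants: 31 2-substituted 1,3-oxazol-4-yl trifluoromethanesulfonate
Product: 32 diol triflate (31 with free C17–OH and C24–OH)
Conditions: HF·pyridine (excess), pyridine, THF, 0 °C to rt
Reagents that add atoms: none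
Why: Fluoride-driven Si–O cleavage with HF·pyridine frees both alcohols (the tertiary ether needing the longer time) and leaves the heteroaryl triflate, bromide and methyl ester intact.

Step 19
Reactants: 33 but-2-yn-1-ol
Product: 34 but-2-ynal
Conditions: MnO2, CH2Cl2, rt; filtered solution used directly
Reagents that add atoms: none
Why: MnO2 oxidises propargylic alcohols selectively to ynals, and the volatile aldehyde is taken on in solution.

Step 20
Reactants: 35 (4R)-4-benzyl-3-propanoyl-1,3-oxazolidin-2-one; 34 but-2-ynal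
Product: 37 (4R)-4-benzyl-3-[(2R,3R)-3-hydroxy-2-methylhex-4-ynoyl]-1,3-oxazolidin-2-one, via dibutylboron Z-enolate 36 (not isolated)
Conditions: Bu2BOTf, Et3N, CH2Cl2, −78 to 0 °C; 34, −78 to 0 °C; H2O2, pH 7 buffer, MeOH
Reagents that add atoms: none
Why: Evans syn-aldol reaction: the (Z)-boron enolate reacts through a Zimmerman–Traxler chair on the face opposite the benzyl group, so the (R)-auxiliary sets C4 and C5 syn with the configuration of the target.

Step 21
Reactants: 37 (4R)-4-benzyl-3-[(2R,3R)-3-hydroxy-2-methylhex-4-ynoyl]-1,3-oxazolidin-2-one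
Product: 38 (4R)-4-benzyl-3-[(2R,3R)-3-[(tert-butyldimethylsilyl)oxy]-2-methylhex-4-ynoyl]-1,3-oxazolidin-2-one
Conditions: TBSOTf, 2,6-lutidine, CH2Cl2, −78 to 0 °C
Reagents that add atoms: tert-butyldimethylsilyl trifluoromethanesulfonate, CC(C)(C)[Si](C)(C)OS(=O)(=O)C(F)(F)F
Why: Silylation of the aldol hydroxyl blocks retro-aldol cleavage and provides the C5 protecting group carried to the last step.

Step 22
Reactants: 38 (4R)-4-benzyl-3-[(2R,3R)-3-[(tert-butyldimethylsilyl)oxy]-2-methylhex-4-ynoyl]-1,3-oxazolidin-2-one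
Product: 39 (2S,3R)-3-[(tert-butyldimethylsilyl)oxy]-2-methylhex-4-yn-1-ol
Conditions: LiBH4, MeOH (1 equiv), Et2O, 0 °C
Reagents that add atoms: none
Why: Reductive removal of the oxazolidinone with LiBH4 gives the primary alcohol (C3) without epimerising C4 and returns the auxiliary.

Step 23
Reactants: 39 (2S,3R)-3-[(tert-butyldimethylsilyl)oxy]-2-methylhex-4-yn-1-ol
Product: 40 (2R,3R)-3-[(tert-butyldimethylsilyl)oxy]-2-methylhex-4-ynal
Conditions: Dess–Martin periodinane, NaHCO3, CH2Cl2, 0 °C to rt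
Reagents that add atoms: none
Why: Buffered Dess–Martin oxidation gives the α-chiral aldehyde without epimerisation when it is used directly.

Step 24
Reactants: 40 (2R,3R)-3-[(tert-butyldimethylsilyl)oxy]-2-methylhex-4-ynal
Product: 41 methyl (2E,4S,5R)-5-[(tert-butyldimethylsilyl)oxy]-4-methyloct-2-en-6-ynoate
Conditions: Ph3P=CHCO2Me, CH2Cl2, rt
Reagents that add atoms: methyl (triphenylphosphoranylidene)acetate, COC(=O)C=P(c1ccccc1)(c1ccccc1)c1ccccc1
Why: Wittig olefination with a stabilised ylide gives the (E)-enoate (C2=C3) under neutral conditions that do not epimerise C4.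

Step 25
Reactants: 41 methyl (2E,4S,5R)-5-[(tert-butyldimethylsilyl)oxy]-4-methyloct-2-en-6-ynoate
Product: 42 methyl (2E,4S,5R,6E)-5-[(tert-butyldimethylsilyl)oxy]-4-methyl-7-(tributylstannyl)octa-2,6-dienoate
Conditions: Bu3SnH, PdCl2(PPh3)2 (5 mol%), THF, 0 °C to rt
Reagents that add atoms: tributyltin hydride, CCCC[SnH](CCCC)CCCC
Why: Palladium-catalysed hydrostannation adds H–Sn syn across the alkyne and should place tin on the less hindered, methyl-bearing C7, away from the branched silyloxy carbon, giving the (E)-alkenylstannane.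

Step 26
Reactants: 42 methyl (2E,4S,5R,6E)-5-[(tert-butyldimethylsilyl)oxy]-4-methyl-7-(tributylstannyl)octa-2,6-dienoate
Product: 43 (2E,4S,5R,6E)-5-[(tert-butyldimethylsilyl)oxy]-4-methyl-7-(tributylstannyl)octa-2,6-dienoic acid
Conditions: LiOH, THF/MeOH/H2O, rt; cold 0.5 M HCl to pH 4
Reagents that add atoms: lithium hydroxide, [Li+].[OH-]
Why: Saponification of the methyl enoate leaves the alkenylstannane and silyl ether intact when the acidification is kept cold and mild.

Step 27
Reactants: 43 (2E,4S,5R,6E)-5-[(tert-butyldimethylsilyl)oxy]-4-methyl-7-(tributylstannyl)octa-2,6-dienoic acid; 32 diol triflate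
Product: 45 C17 ester of 32 with acid 43 (oxazol-4-yl triflate and C7 stannane in one molecule; C5-OTBS; free C24–OH), via trichlorobenzoyl mixed anhydride 44 (not isolated)
Conditions: 2,4,6-Cl3C6H2COCl, Et3N, THF, rt; 32, DMAP, toluene, rt
Reagents that add atoms: none
Why: Yamaguchi esterification: DMAP transfers the dienoyl group from the mixed anhydride to the secondary C17–OH, whose ring face is unencumbered, while the tertiary C24–OH is too hindered to be acylated.

Step 28
Reactants: 45 C17 ester of 32 with acid 43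
Product: 46 macrolide with C5-OTBS and C25 methyl ester
Conditions: Pd(PPh3)4 (20 mol%), CuCl, LiCl, DMSO/THF, 60 °C, 1 mM
Reagents that add atoms: none
Why: Intramolecular Stille coupling under CuCl/LiCl promotion, conditions made for 1-substituted vinylstannanes and triflates, forms the C7–C8 bond with retention of the (E) geometry and closes the 18-membered ring at high dilution.

Step 29
Reactants: 46 macrolide with C5-OTBS and C25 methyl ester
Product: 47 macrolide with C5-OTBS and free C25 carboxylic acid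
Conditions: Me3SnOH, ClCH2CH2Cl, 80 °C; 5% HCl work-up
Reagents that add atoms: trimethyltin hydroxide, C[Sn](C)(C)O
Why: Trimethyltin hydroxide hydrolyses methyl esters under near-neutral conditions and is helped by the α-hydroxy group, so the C25 ester should be cleaved while the hindered macrolactone is kept.

Step 30
Reactants: 47 macrolide with C5-OTBS and free C25 carboxylic acid
Product: 48 CNP0163177.2
Conditions: HF·pyridine, pyridine, THF, 0 °C to rt
Reagents that add atoms: none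
Why: Buffered HF·pyridine removes the last silyl ether from the allylic C5–OH under conditions the lactone, bromide, alkenes and acid should tolerate.

## Compound list

1 | (S)-citronellal | O=CC[C@@H](C)CCC=C(C)C | starting material
2 | methyl (2Z,5S)-5,9-dimethyldeca-2,8-dienoate | COC(=O)/C=C\C[C@@H](C)CCC=C(C)C | intermediate
3 | (2Z,5S)-5,9-dimethyldeca-2,8-dien-1-ol | OC/C=C\C[C@@H](C)CCC=C(C)C | intermediate
4 | [(2S,3R)-3-[(2S)-2,6-dimethylhept-5-en-1-yl]oxiran-2-yl]methanol | CC(C)=CCC[C@H](C)C[C@H]1O[C@H]1CO | intermediate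
5 | methyl (4S)-5-[(2R,3S)-3-(hydroxymethyl)oxiran-2-yl]-4-methylpentanoate | COC(=O)CC[C@H](C)C[C@H]1O[C@H]1CO | intermediate
6 | methyl (4S)-5-[(2R,3R)-3-formyloxiran-2-yl]-4-methylpentanoate | COC(=O)CC[C@H](C)C[C@H]1O[C@H]1C=O | intermediate
7 | ethynyltrimethylsilane | C#C[Si](C)(C)C | starting material
8 | propargyl bromide | BrCC#C | starting material
9 | [(trimethylsilyl)ethynyl]magnesium bromide | C[Si](C)(C)C#C[Mg]Br | intermediate
10 | trimethyl(penta-1,4-diyn-1-yl)silane | C#CCC#C[Si](C)(C)C | intermediate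
11 | dimethyl[(1E)-2-methyl-5-(trimethylsilyl)pent-1-en-4-yn-1-yl]alumane | C[Al](C)/C=C(\C)CC#C[Si](C)(C)C | intermediate
12 | [(4E)-5-iodo-4-methylpent-4-en-1-yn-1-yl]trimethylsilane | I/C=C(\C)CC#C[Si](C)(C)C | intermediate
13 | [(1E)-2-methyl-5-(trimethylsilyl)pent-1-en-4-yn-1-yl]lithium | [Li]/C=C(\C)CC#C[Si](C)(C)C | intermediate
14 | lithium dimethyl[(1E)-2-methyl-5-(trimethylsilyl)pent-1-en-4-yn-1-yl]zincate | [Li+].C[Zn-](C)/C=C(\C)CC#C[Si](C)(C)C | intermediate
15 | methyl (4S)-5-[(2R,3S)-3-[(1S,2E)-1-hydroxy-3-methyl-6-(trimethylsilyl)hex-2-en-5-yn-1-yl]oxiran-2-yl]-4-methylpentanoate | COC(=O)CC[C@H](C)C[C@H]1O[C@H]1[C@@H](O)/C=C(\C)CC#C[Si](C)(C)C | intermediate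
16 | methyl (4S)-5-[(2R,3R)-3-[(1S,2E)-1-[(tert-butyldimethylsilyl)oxy]-3-methyl-6-(trimethylsilyl)hex-2-en-5-yn-1-yl]oxiran-2-yl]-4-methylpentanoate | COC(=O)CC[C@H](C)C[C@H]1O[C@H]1[C@@H](O[Si](C)(C)C(C)(C)C)/C=C(\C)CC#C[Si](C)(C)C | intermediate
17 | C18/C19 bromonium ion of 16 (Br on the face anti to the C17 silyloxy group) | COC(=O)CC[C@H](C)C[C@H]1O[C@H]1[C@@H](O[Si](C)(C)C(C)(C)C)[C@@H]2[Br+][C@@]2(C)CC#C[Si](C)(C)C | intermediate
18 | bicyclic epoxonium ion (O bonded to C15, C16 and C19; oxolane already closed) | COC(=O)CC[C@H](C)C[C@H]1[O+]2[C@H]1[C@@H](O[Si](C)(C)C(C)(C)C)[C@H](Br)[C@@]2(C)CC#C[Si](C)(C)C | intermediate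
19 | methyl (4S,6S)-6-[(2R,3R,4S,5R)-4-bromo-3-[(tert-butyldimethylsilyl)oxy]-5-methyl-5-[3-(trimethylsilyl)prop-2-yn-1-yl]oxolan-2-yl]-6-methoxy-4-methylhexanoate | CC(C)(C)[Si](C)(C)O[C@@H]1[C@@H]([C@@H](OC)C[C@@H](C)CCC(=O)OC)O[C@](C)(CC#C[Si](C)(C)C)[C@H]1Br | intermediate
20 | (4S,6S)-6-[(2R,3R,4S,5R)-4-bromo-3-[(tert-butyldimethylsilyl)oxy]-5-methyl-5-(prop-2-yn-1-yl)oxolan-2-yl]-6-methoxy-4-methylhexanoic acid | OC(=O)CC[C@H](C)C[C@H](OC)[C@H]1O[C@](C)(CC#C)[C@@H](Br)[C@@H]1O[Si](C)(C)C(C)(C)C | intermediate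
21 | methyl (2S)-2-methyloxirane-2-carboxylate | COC(=O)[C@]1(C)CO1 | starting material
22 | dilithio derivative of 20 (lithium carboxylate, lithium acetylide) | [Li]OC(=O)CC[C@H](C)C[C@H](OC)[C@H]1O[C@](C)(CC#C[Li])[C@@H](Br)[C@@H]1O[Si](C)(C)C(C)(C)C | intermediate
23 | (4S,6S)-6-[(2R,3R,4S,5R)-4-bromo-3-[(tert-butyldimethylsilyl)oxy]-5-[(5S)-5-hydroxy-6-methoxy-5-methyl-6-oxohex-2-yn-1-yl]-5-methyloxolan-2-yl]-6-methoxy-4-methylhexanoic acid | OC(=O)CC[C@H](C)C[C@H](OC)[C@H]1O[C@](C)(CC#CC[C@](C)(O)C(=O)OC)[C@@H](Br)[C@@H]1O[Si](C)(C)C(C)(C)C | intermediate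
24 | (4S,6S)-6-[(2R,3R,4S,5R)-4-bromo-3-[(tert-butyldimethylsilyl)oxy]-5-[(2Z,5S)-5-hydroxy-6-methoxy-5-methyl-6-oxohex-2-en-1-yl]-5-methyloxolan-2-yl]-6-methoxy-4-methylhexanoic acid | OC(=O)CC[C@H](C)C[C@H](OC)[C@H]1O[C@](C)(C/C=C\C[C@](C)(O)C(=O)OC)[C@@H](Br)[C@@H]1O[Si](C)(C)C(C)(C)C | intermediate
25 | tert-butyldimethylsilyl ester of 26 (C10 silyl ester, C17-OTBS, C24-OTBS) | CC(C)(C)[Si](C)(C)OC(=O)CC[C@H](C)C[C@H](OC)[C@H]1O[C@](C)(C/C=C\C[C@](C)(O[Si](C)(C)C(C)(C)C)C(=O)OC)[C@@H](Br)[C@@H]1O[Si](C)(C)C(C)(C)C | intermediate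
26 | (4S,6S)-6-[(2R,3R,4S,5R)-4-bromo-3-[(tert-butyldimethylsilyl)oxy]-5-[(2Z,5S)-5-[(tert-butyldimethylsilyl)oxy]-6-methoxy-5-methyl-6-oxohex-2-en-1-yl]-5-methyloxolan-2-yl]-6-methoxy-4-methylhexanoic acid | OC(=O)CC[C@H](C)C[C@H](OC)[C@H]1O[C@](C)(C/C=C\C[C@](C)(O[Si](C)(C)C(C)(C)C)C(=O)OC)[C@@H](Br)[C@@H]1O[Si](C)(C)C(C)(C)C | intermediate
27 | mixed anhydride of 26 with isobutyl carbonic acid | CC(C)COC(=O)OC(=O)CC[C@H](C)C[C@H](OC)[C@H]1O[C@](C)(C/C=C\C[C@](C)(O[Si](C)(C)C(C)(C)C)C(=O)OC)[C@@H](Br)[C@@H]1O[Si](C)(C)C(C)(C)C | intermediate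
28 | primary C10 carboxamide of 26 (13S,15S,16R,17R,18S,19R,24S; 21Z) | NC(=O)CC[C@H](C)C[C@H](OC)[C@H]1O[C@](C)(C/C=C\C[C@](C)(O[Si](C)(C)C(C)(C)C)C(=O)OC)[C@@H](Br)[C@@H]1O[Si](C)(C)C(C)(C)C | intermediate
29 | acyl isocyanate of 28 | O=C=NC(=O)CC[C@H](C)C[C@H](OC)[C@H]1O[C@](C)(C/C=C\C[C@](C)(O[Si](C)(C)C(C)(C)C)C(=O)OC)[C@@H](Br)[C@@H]1O[Si](C)(C)C(C)(C)C | intermediate
30 | 2-substituted 1,3-oxazol-4(5H)-one (ring C2 = C10; C17-OTBS, C24-OTBS, C25 methyl ester) | O=C1COC(=N1)CC[C@H](C)C[C@H](OC)[C@H]2O[C@](C)(C/C=C\C[C@](C)(O[Si](C)(C)C(C)(C)C)C(=O)OC)[C@@H](Br)[C@@H]2O[Si](C)(C)C(C)(C)C | intermediate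
31 | 2-substituted 1,3-oxazol-4-yl trifluoromethanesulfonate (C17-OTBS, C24-OTBS, C25 methyl ester) | O=S(=O)(Oc1coc(n1)CC[C@H](C)C[C@H](OC)[C@H]2O[C@](C)(C/C=C\C[C@](C)(O[Si](C)(C)C(C)(C)C)C(=O)OC)[C@@H](Br)[C@@H]2O[Si](C)(C)C(C)(C)C)C(F)(F)F | intermediate
32 | diol triflate: 31 with free C17–OH and C24–OH (13S,15S,16S,17R,18S,19R,24S; 21Z) | O=S(=O)(Oc1coc(n1)CC[C@H](C)C[C@H](OC)[C@H]2O[C@](C)(C/C=C\C[C@](C)(O)C(=O)OC)[C@@H](Br)[C@@H]2O)C(F)(F)F | intermediate
33 | but-2-yn-1-ol | CC#CCO | starting material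
34 | but-2-ynal | CC#CC=O | intermediate
35 | (4R)-4-benzyl-3-propanoyl-1,3-oxazolidin-2-one | CCC(=O)N1[C@H](Cc2ccccc2)COC1=O | starting material
36 | (Z)-dibutylboron enolate of 35 | C/C=C(\OB(CCCC)CCCC)N1[C@H](Cc2ccccc2)COC1=O | intermediate
37 | (4R)-4-benzyl-3-[(2R,3R)-3-hydroxy-2-methylhex-4-ynoyl]-1,3-oxazolidin-2-one | CC#C[C@H](O)[C@@H](C)C(=O)N1[C@H](Cc2ccccc2)COC1=O | intermediate
38 | (4R)-4-benzyl-3-[(2R,3R)-3-[(tert-butyldimethylsilyl)oxy]-2-methylhex-4-ynoyl]-1,3-oxazolidin-2-one | CC#C[C@H](O[Si](C)(C)C(C)(C)C)[C@@H](C)C(=O)N1[C@H](Cc2ccccc2)COC1=O | intermediate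
39 | (2S,3R)-3-[(tert-butyldimethylsilyl)oxy]-2-methylhex-4-yn-1-ol | CC#C[C@H](O[Si](C)(C)C(C)(C)C)[C@@H](C)CO | intermediate
40 | (2R,3R)-3-[(tert-butyldimethylsilyl)oxy]-2-methylhex-4-ynal | CC#C[C@H](O[Si](C)(C)C(C)(C)C)[C@@H](C)C=O | intermediate
41 | methyl (2E,4S,5R)-5-[(tert-butyldimethylsilyl)oxy]-4-methyloct-2-en-6-ynoate | CC#C[C@H](O[Si](C)(C)C(C)(C)C)[C@@H](C)/C=C/C(=O)OC | intermediate
42 | methyl (2E,4S,5R,6E)-5-[(tert-butyldimethylsilyl)oxy]-4-methyl-7-(tributylstannyl)octa-2,6-dienoate | CCCC[Sn](CCCC)(CCCC)/C(C)=C/[C@H](O[Si](C)(C)C(C)(C)C)[C@@H](C)/C=C/C(=O)OC | intermediate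
43 | (2E,4S,5R,6E)-5-[(tert-butyldimethylsilyl)oxy]-4-methyl-7-(tributylstannyl)octa-2,6-dienoic acid | CCCC[Sn](CCCC)(CCCC)/C(C)=C/[C@H](O[Si](C)(C)C(C)(C)C)[C@@H](C)/C=C/C(=O)O | intermediate
44 | mixed anhydride of 43 with 2,4,6-trichlorobenzoic acid | CCCC[Sn](CCCC)(CCCC)/C(C)=C/[C@H](O[Si](C)(C)C(C)(C)C)[C@@H](C)/C=C/C(=O)OC(=O)c1c(Cl)cc(Cl)cc1Cl | intermediate
45 | C17 ester of 32 with 43 (4S,5R,13S,15S,16R,17R,18S,19R,24S; 2E,6E,21Z) | O=S(=O)(Oc1coc(n1)CC[C@H](C)C[C@H](OC)[C@H]2O[C@](C)(C/C=C\C[C@](C)(O)C(=O)OC)[C@@H](Br)[C@@H]2OC(=O)/C=C/[C@H](C)[C@@H](O[Si](C)(C)C(C)(C)C)/C=C(\C)[Sn](CCCC)(CCCC)CCCC)C(F)(F)F | intermediate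
46 | macrolide with C5-OTBS and C25 methyl ester | CO[C@H]1C[C@@H](C)CCc2nc(co2)/C(C)=C/[C@H](O[Si](C)(C)C(C)(C)C)[C@@H](C)/C=C/C(=O)O[C@@H]2[C@@H]1O[C@](C)(C/C=C\C[C@](C)(O)C(=O)OC)[C@H]2Br | intermediate
47 | macrolide with C5-OTBS and free C25 acid | CO[C@H]1C[C@@H](C)CCc2nc(co2)/C(C)=C/[C@H](O[Si](C)(C)C(C)(C)C)[C@@H](C)/C=C/C(=O)O[C@@H]2[C@@H]1O[C@](C)(C/C=C\C[C@](C)(O)C(=O)O)[C@H]2Br | intermediate
48 | CNP0163177.2 (4S,5R,13S,15S,16R,17R,18S,19R,24S; 2E,6E,21Z) | CO[C@H]1C[C@@H](C)CCc2nc(co2)/C(C)=C/[C@H](O)[C@@H](C)/C=C/C(=O)O[C@@H]2[C@@H]1O[C@](C)(C/C=C\C[C@](C)(O)C(=O)O)[C@H]2Br | target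

## Step count and risks

Total step count: 30. Longest linear sequence: 20 steps (steps 1–5, 8–18, 27–30).

Steps most likely to fail:

1. Step 10 (key step). Methanol may add directly to the bromonium ion before the epoxide oxygen does, bromonium formation may occur on the wrong alkene face, or the epoxonium ion may be opened at C16 to give a six-membered ether. Fallback (sets out from 16, returns at 19): the cascade is split into two known reactions. Acid-catalysed methanolysis of the epoxide (CSA cat., MeOH/CH2Cl2, 0 °C) should open it at C15, the carbon remote from the C17–O bond, with inversion, giving methyl (4S,6S,7R,8S,9E)-8-[(tert-butyldimethylsilyl)oxy]-7-hydroxy-6-methoxy-4,10-dimethyl-13-(trimethylsilyl)tridec-9-en-12-ynoate F1. NBS in CH2Cl2 at 0 °C then closes the oxolane by 5-endo bromoetherification of the C16 hydroxyl onto the tertiary C19, giving 19.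

2. Step 12. The carboxylate–acetylide dianion may aggregate and react sluggishly, the carboxylate may sequester BF3, or the acetylide may be consumed by the ester of the glycidate. Fallback (sets out from 20, returns at 23): the acid is masked so that a mono-anion is used. Boc2O, DMAP and t-BuOH give tert-butyl (4S,6S)-6-[(2R,3R,4S,5R)-4-bromo-3-[(tert-butyldimethylsilyl)oxy]-5-methyl-5-(prop-2-yn-1-yl)oxolan-2-yl]-6-methoxy-4-methylhexanoate F2. Its lithium acetylide (n-BuLi 1 equiv, −78 °C; tert-butyl esters resist addition at this temperature) with BF3·OEt2 and 21 gives the tert-butyl ester of 23 F3. TMSOTf/2,6-lutidine then cleaves the tert-butyl ester selectively (methyl ester and TBS ether untouched), and mild aqueous work-up removes the transient silyl groups to give 23.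

3. Step 28. Transmetalation of the hindered 1-methylalkenylstannane may be slow at the dilution needed for ring closure, so that protodestannylation or oligomerisation takes over. Fallback (sets out from 32 and 43, returns at 46): the order of the two bond formations is reversed. Intermolecular Stille coupling of 32 with 43 (same Pd/CuCl/LiCl system, 0.1 M, acid as its carboxylate) gives the seco acid (C1 acid, free C17–OH, C5-OTBS, C7–C8 bond formed) F4. Yamaguchi macrolactonisation at high dilution then closes the ring at the C17–O bond, the tertiary C24–OH not competing, and gives 46.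

Further compounds
F1 | step 10 | methyl (4S,6S,7R,8S,9E)-8-[(tert-butyldimethylsilyl)oxy]-7-hydroxy-6-methoxy-4,10-dimethyl-13-(trimethylsilyl)tridec-9-en-12-ynoate | COC(=O)CC[C@H](C)C[C@H](OC)[C@@H](O)[C@@H](O[Si](C)(C)C(C)(C)C)/C=C(\C)CC#C[Si](C)(C)C
F2 | step 12 | tert-butyl (4S,6S)-6-[(2R,3R,4S,5R)-4-bromo-3-[(tert-butyldimethylsilyl)oxy]-5-methyl-5-(prop-2-yn-1-yl)oxolan-2-yl]-6-methoxy-4-methylhexanoate | CC(C)(C)OC(=O)CC[C@H](C)C[C@H](OC)[C@H]1O[C@](C)(CC#C)[C@@H](Br)[C@@H]1O[Si](C)(C)C(C)(C)C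
F3 | step 12 | tert-butyl ester of 23 | CC(C)(C)OC(=O)CC[C@H](C)C[C@H](OC)[C@H]1O[C@](C)(CC#CC[C@](C)(O)C(=O)OC)[C@@H](Br)[C@@H]1O[Si](C)(C)C(C)(C)C
F4 | step 28 | seco acid (C7–C8 bond formed, C1 acid, free C17–OH and C24–OH, C5-OTBS) | OC(=O)/C=C/[C@H](C)[C@@H](O[Si](C)(C)C(C)(C)C)/C=C(\C)c1coc(n1)CC[C@H](C)C[C@H](OC)[C@H]2O[C@](C)(C/C=C\C[C@](C)(O)C(=O)OC)[C@@H](Br)[C@@H]2O
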